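Numbering follows daucane: C1 quaternary C–CH3, C2–C3 ring CH2, C4 isopropyl carbinol, C5 ring-fusion CH, C6 ester carbon, C7=C8(CH3), C9 free carbinol, C10 CH2; β is the face of the C1 methyl, α that of H-5.
Retrosynthesis: the C6–O vanillate is cut first; the hydroazulene is traced to an oxygen-bridged [5+2] adduct by cutting C5–C1 and C9–C10 (C5–O–C9 closed, C8 methyl removed); the acyclic precursor is cut at C5–C6 (furyl anion + aldehyde) and C2–C3 (methallyl Grignard + epoxide).
Enabling feature: C6(O)–C7=C8–C9(O) of the seven-membered ring, with C5 attached, is a masked 2-furylcarbinol (furan C2–C5 = C6–C9), hence a 3-oxidopyrylium whose termini C5 and C9 can be spanned by the C1=C10 methallyl alkene hanging from C4 through C3–C2.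
Forward order: chain assembly, pyranone ring from the furan, then cyclopentane (C1–C5) and cycloheptene (C5–C10, C1) together in one cycloaddition; afterwards the C5–O–C9 bridge is cut, the C8 methyl and C7=C8 are installed, C9 is inverted, C6 reduced and acylated.
Stereochemistry: C4 from a Sharpless epoxidation; C1 and the α bridge at C5/C9 relayed from C4 in the cycloaddition; H-5 on protonation after C5–O cleavage; C9 by Mitsunobu inversion; C6 by hydride delivery directed by the C4 hydroxyl.

Key step: step 9

Assumption: 1, 4 (as its THF solution), 8 and 22 are taken as catalogue compounds; centres that vanish in the ylide (the carbinol carbon of 10, ring C2 and C6 of 11 and 12) are carried as mixtures.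

Step 1
Reactants: 1 3-methyl-2-methylenebutanal (2-isopropylacrolein)
Product: 2 3-methyl-2-methylenebutan-1-ol
Conditions: NaBH4, CeCl3·7H2O, MeOH, 0 °C
Reagents that add atoms: none
Why: Luche reduction delivers hydride only to the carbonyl carbon, so the 2-substituted acrolein should give the allylic alcohol without conjugate reduction.

Step 2
Reactants: 2 3-methyl-2-methylenebutan-1-ol
Product: 3 (R)-(2-isopropyloxiran-2-yl)methanol
Conditions: Ti(OiPr)4 (cat.), D-(−)-diisopropyl tartrate (cat.), t-BuOOH, 4 Å molecular sieves, CH2Cl2, −20 °C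
Reagents that add atoms: tert-butyl hydroperoxide, CC(C)(C)OO
Why: Sharpless asymmetric epoxidation of a 2-substituted allylic alcohol, in which the Ti(OiPr)4–D-(−)-tartrate complex delivers oxygen to the alkene face that gives the (R)-epoxide (the L-(+)-ester would give S) and so sets C4 of the target.

Step 3
Reactants: 3 (R)-(2-isopropyloxiran-2-yl)methanol; 4 methallylmagnesium chloride
Product: 5 (R)-2-isopropyl-5-methylhex-5-ene-1,2-diol
Conditions: 4 (3.5 equiv), CuI (10 mol%), THF, −30 → 0 °C; aq. NH4Cl
Reagents that add atoms: none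
Why: Copper-catalysed SN2 opening of the epoxide at its unsubstituted CH2 terminus by the (symmetrical) allylic Grignard reagent forms C2–C3 without touching the tertiary centre; the first equivalent is spent on the hydroxyl, and a Payne shift of this epoxy alkoxide is degenerate.

Step 4
Reactants: 5 (R)-2-isopropyl-5-methylhex-5-ene-1,2-diol
Product: 6 (R)-2-isopropyl-5-methyl-1,2-bis(triethylsilyloxy)hex-5-ene
Conditions: Et3SiOTf, 2,6-lutidine, CH2Cl2, −78 → 0 °C
Reagents that add atoms: triethylsilyl trifluoromethanesulfonate, CC[Si](CC)(CC)OS(=O)(=O)C(F)(F)F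
Why: Silyl triflate silylation is strong enough for the tertiary hydroxyl, and covering both oxygens lets the primary one be unmasked oxidatively in the next step.

Step 5
Reactants: 6 (R)-2-isopropyl-5-methyl-1,2-bis(triethylsilyloxy)hex-5-ene
Product: 7 (R)-2-isopropyl-5-methyl-2-(triethylsilyloxy)hex-5-enal
Conditions: (COCl)2, DMSO, CH2Cl2, −78 → −30 °C; then Et3N, −78 °C → rt
Reagents that add atoms: none
Why: Swern oxidation in which the chlorosulfonium reagent cleaves only the primary triethylsilyl ether and oxidises it directly to the aldehyde, while the tertiary silyl ether survives and the aldehyde, having no α-hydrogen, cannot epimerise.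

Step 6
Reactants: 7 (R)-2-isopropyl-5-methyl-2-(triethylsilyloxy)hex-5-enal; 8 furan
Product: 10 (2R)-1-(furan-2-yl)-2-isopropyl-5-methyl-2-(triethylsilyloxy)hex-5-en-1-ol as both C1 epimers, via 2-furyllithium 9 (not isolated)
Conditions: 8, n-BuLi, THF, −78 → 0 °C; then 7, −78 °C; aq. NH4Cl at −78 °C
Reagents that add atoms: none
Why: 1,2-addition of an organolithium to a non-enolisable aldehyde forms C5–C6; the new carbinol centre needs no control because it becomes sp2 in step 9, and the cold quench guards against silyl migration to the new alkoxide.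

Step 7
Reactants: 10 (2R)-1-(furan-2-yl)-2-isopropyl-5-methyl-2-(triethylsilyloxy)hex-5-en-1-ol
Product: 11 6-hydroxy-2-[(3R)-2,6-dimethyl-3-(triethylsilyloxy)hept-6-en-3-yl]-2H-pyran-3(6H)-one
Conditions: VO(acac)2 (5 mol%), t-BuOOH, CH2Cl2, 0 °C → rt
Reagents that add atoms: tert-butyl hydroperoxide, CC(C)(C)OO
Why: Achmatowicz oxidative rearrangement: hydroxyl-directed oxidation of the furan and ring expansion to the lactol pyranone, chemoselective over the remote 1,1-disubstituted alkene.

Step 8
Reactants: 11 6-hydroxy-2-[(3R)-2,6-dimethyl-3-(triethylsilyloxy)hept-6-en-3-yl]-2H-pyran-3(6H)-one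
Product: 12 6-acetoxy-2-[(3R)-2,6-dimethyl-3-(triethylsilyloxy)hept-6-en-3-yl]-2H-pyran-3(6H)-one
Conditions: Ac2O, pyridine, DMAP (cat.), CH2Cl2, 0 °C
Reagents that add atoms: acetic anhydride, CC(=O)OC(C)=O
Why: DMAP-catalysed acylation of the lactol hydroxyl, the only free hydroxyl, installs the anomeric leaving group needed for pyrylium formation.

Step 9
Reactants: 12 6-acetoxy-2-[(3R)-2,6-dimethyl-3-(triethylsilyloxy)hept-6-en-3-yl]-2H-pyran-3(6H)-one
Product: 14 5-methyl-2-(propan-2-yl)-2-(triethylsilyloxy)-11-oxatricyclo[5.3.1.0^1,5]undec-8-en-10-one (daucane numbering: C5–O–C9 bridge α; 1-methyl β; 4-silyloxy β; C6 ketone; C7=C8), via 3-oxidopyrylium ylide 13 (not isolated)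
Conditions: DBU (1.5 equiv), MeCN (0.01 M), rt → 60 °C
Reagents that add atoms: none
Why: DBU enolises the acetoxypyranone and acetate leaves, giving the planar 3-oxidopyrylium 13, a carbonyl-ylide-type dipole whose ring carbons flanking oxygen (C5 and C9 of the target) add suprafacially across the tethered C1=C10 alkene in a concerted, thermally allowed six-electron [5+2] cycloaddition that forms C5–C1 and C9–C10. The closest known reaction type is the intramolecular 3-oxidopyrylium–alkene [5+2] cycloaddition of 6-acetoxy-2H-pyran-3(6H)-ones carrying an unactivated alkene on a three-atom tether at C2; the fully substituted tether carbon and the 1,1-disubstituted alkene only extend that substrate class. The seven-membered carbocycle (C5–C10 and C1) closes through the cycloaddition itself, as an oxygen-bridged cycloheptenone, and the cyclopentane (C1–C5) closes through the same C5–C1 bond, exo with respect to the alkene, because the C4–C3–C2 tether can only span the bridgehead and the exo position of the new two-carbon bridge. This geometry puts the oxygen bridge on one face at C5 and C9 and the C1 methyl endo, anti to the bridge, so the three new centres are fixed relative to one another and the methyl is trans to the position H-5 will take. The selectivity needed is the choice of pyrylium face relative to C4, and 1,3-allylic strain should provide it: of the two C4 groups not held in the tether, only the ether oxygen (SiEt3 turned outward) can sit in the pyrylium plane beside the oxido oxygen on C6, so the branched isopropyl group turns to the face opposite the alkene and C1 forms with its methyl cis to the C4 oxygen. High dilution suppresses ylide dimerisation, and the silyl ether keeps the C4 oxygen from closing a bicyclic acetal onto the acetoxy-bearing carbon.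

Step 10
Reactants: 14 tricyclic enone (oxygen-bridged cycloadduct)
Product: 15 5α,9α-epoxy-4β-(triethylsilyloxy)-8βH-daucan-6-one (8-methyl α; 1-methyl β)
Conditions: Me2CuLi (from CuI and 2 MeLi), Et2O, −78 → −30 °C; aq. NH4Cl
Reagents that add atoms: lithium dimethylcuprate, [Li+].C[Cu-]C
Why: Conjugate addition of Me2CuLi to the bicyclic enone from the exo face (the side of the oxygen bridge, away from the two-carbon bridge and its endo methyl) installs the C8 methyl at a temporary stereocentre and leaves only the C5–O bond α to the ketone for the following reduction.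

Step 11
Reactants: 15 5α,9α-epoxy-4β-(triethylsilyloxy)-8βH-daucan-6-one
Product: 16 9α-hydroxy-4β-(triethylsilyloxy)-5αH,8βH-daucan-6-one (trans-fused)
Conditions: SmI2 (2.5 equiv), THF–MeOH (10:1), −78 °C
Reagents that add atoms: none
Why: Reductive cleavage of an α-alkoxy ketone by SmI2 expels the C5 alkoxide and frees the C9 hydroxyl, and protonation of the resulting samarium enolate on the face the oxygen has just left (by the nearby C9 hydroxyl or its samarium-bound methanol) should place H-5 α, trans to the C1 methyl, which is also expected to be the more stable ring fusion.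

Step 12
Reactants: 16 9α-hydroxy-4β-(triethylsilyloxy)-5αH,8βH-daucan-6-one
Product: 17 4β-(triethylsilyloxy)-6,9α-bis(trimethylsilyloxy)-5αH,8βH-dauc-6-ene
Conditions: Me3SiCl (5 equiv), LiN(iPr)2 (2.5 equiv, added last), THF, −78 °C
Reagents that add atoms: chlorotrimethylsilane, C[Si](C)(C)Cl
Why: Kinetic enolisation by the hindered lithium amide under internal silyl chloride quench removes a C7 methylene proton rather than the C5 methine buried between two quaternary carbons, giving the C6=C7 silyl enol ether and silylating the C9 hydroxyl in the same operation.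

Step 13
Reactants: 17 4β-(triethylsilyloxy)-6,9α-bis(trimethylsilyloxy)-5αH,8βH-dauc-6-ene
Product: 18 4β-(triethylsilyloxy)-9α-(trimethylsilyloxy)dauc-7-en-6-one
Conditions: Pd(OAc)2 (1.1 equiv), MeCN, rt
Reagents that add atoms: none
Why: Saegusa–Ito oxidation: the palladium enolate formed from the silyl enol ether loses H-8 by β-hydride elimination, giving the C7=C8 enone and erasing the temporary C8 centre.

Step 14
Reactants: 18 4β-(triethylsilyloxy)-9α-(trimethylsilyloxy)dauc-7-en-6-one
Product: 19 4β,9α-dihydroxydauc-7-en-6-one (1-methyl β; H-5 α)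
Conditions: HF·pyridine, pyridine, THF, 0 °C → rt
Reagents that add atoms: none
Why: Buffered fluoride desilylation removes both silyl ethers without base, so the β-hydroxy ketone should neither dehydrate nor undergo retro-aldol cleavage.

Step 15
Reactants: 19 4β,9α-dihydroxydauc-7-en-6-one
Product: 20 9β-(chloroacetoxy)-4β-hydroxydauc-7-en-6-one
Conditions: ClCH2CO2H, PPh3, DIAD, toluene, 0 °C → rt
Reagents that add atoms: chloroacetic acid, OC(=O)CCl
Why: Mitsunobu reaction: the secondary allylic C9 hydroxyl is activated as its oxyphosphonium salt and displaced with inversion by chloroacetate, an acidic and small nucleophile suited to hindered alcohols, turning the bridge-derived 9α oxygen into the 9β ester while the tertiary C4 hydroxyl stays inert.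

Step 16
Reactants: 20 9β-(chloroacetoxy)-4β-hydroxydauc-7-en-6-one
Product: 21 9β-(chloroacetoxy)dauc-7-ene-4β,6α-diol
Conditions: Me4NBH(OAc)3 (5 equiv), MeCN–AcOH (1:1), −30 → 0 °C
Reagents that add atoms: none
Why: Hydroxyl-directed triacetoxyborohydride reduction (Evans–Saksena): the C4 hydroxyl exchanges onto boron and hydride is delivered intramolecularly to the β face of the C6 carbonyl, 1,2 only, giving the 6α alcohol anti to the C4 oxygen.

Step 17
Reactants: 21 9β-(chloroacetoxy)dauc-7-ene-4β,6α-diol; 22 4-acetoxy-3-methoxybenzoic acid (O-acetylvanillic acid)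
Product: 24 9β-(chloroacetoxy)-4β-hydroxydauc-7-en-6α-yl 4-acetoxy-3-methoxybenzoate, via 4-acetoxy-3-methoxybenzoyl chloride 23 (not isolated)
Conditions: 22, (COCl)2, DMF (cat.), CH2Cl2, 0 °C → rt, evaporate; then 21, pyridine, DMAP (cat.), CH2Cl2, 0 °C → rt
Reagents that add atoms: none
Why: DMAP-catalysed acylation by the aroyl chloride esterifies the only secondary hydroxyl (allylic, C6); the tertiary C4 hydroxyl is too hindered to react and the phenol is masked as its acetate.

Step 18
Reactants: 24 9β-(chloroacetoxy)-4β-hydroxydauc-7-en-6α-yl 4-acetoxy-3-methoxybenzoate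
Product: 25 4β,9β-dihydroxydauc-7-en-6α-yl 4-hydroxy-3-methoxybenzoate, i.e. (3R,3aS,4S,7R,8aR)-3,7-dihydroxy-6,8a-dimethyl-3-(propan-2-yl)-1,2,3,3a,4,7,8,8a-octahydroazulen-4-yl 4-hydroxy-3-methoxybenzoate (target)
Conditions: NH3 (7 M in MeOH), THF, 0 °C
Reagents that add atoms: none
Why: Ammonolysis discriminates by ester reactivity: the chloroacetate and the aryl acetate should be cleaved far faster than the hindered, electron-rich secondary vanillate, which is left as the target.

Compound list
1 | 3-methyl-2-methylenebutanal (2-isopropylacrolein) | CC(C)C(=C)C=O | starting material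
2 | 3-methyl-2-methylenebutan-1-ol | CC(C)C(=C)CO | intermediate
3 | (R)-(2-isopropyloxiran-2-yl)methanol | OC[C@]1(C(C)C)CO1 | intermediate
4 | methallylmagnesium chloride (2-methylprop-2-en-1-ylmagnesium chloride) | C=C(C)C[Mg]Cl | starting material
5 | (R)-2-isopropyl-5-methylhex-5-ene-1,2-diol | C=C(C)CC[C@@](O)(C(C)C)CO | intermediate
6 | (R)-2-isopropyl-5-methyl-1,2-bis(triethylsilyloxy)hex-5-ene | C=C(C)CC[C@@](O[Si](CC)(CC)CC)(C(C)C)CO[Si](CC)(CC)CC | intermediate
7 | (R)-2-isopropyl-5-methyl-2-(triethylsilyloxy)hex-5-enal | C=C(C)CC[C@@](O[Si](CC)(CC)CC)(C(C)C)C=O | intermediate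
8 | furan | c1ccoc1 | starting material
9 | 2-furyllithium | [Li]c1ccco1 | intermediate
10 | (2R)-1-(furan-2-yl)-2-isopropyl-5-methyl-2-(triethylsilyloxy)hex-5-en-1-ol (both C1 epimers) | C=C(C)CC[C@@](O[Si](CC)(CC)CC)(C(C)C)C(O)c1ccco1 | intermediate
11 | 6-hydroxy-2-[(3R)-2,6-dimethyl-3-(triethylsilyloxy)hept-6-en-3-yl]-2H-pyran-3(6H)-one (ring C2 and C6 as mixtures) | C=C(C)CC[C@@](O[Si](CC)(CC)CC)(C(C)C)C1OC(O)C=CC1=O | intermediate
12 | 6-acetoxy-2-[(3R)-2,6-dimethyl-3-(triethylsilyloxy)hept-6-en-3-yl]-2H-pyran-3(6H)-one (ring C2 and C6 as mixtures) | C=C(C)CC[C@@](O[Si](CC)(CC)CC)(C(C)C)C1OC(OC(C)=O)C=CC1=O | intermediate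
13 | 2-[(3R)-2,6-dimethyl-3-(triethylsilyloxy)hept-6-en-3-yl]pyrylium-3-olate (3-oxidopyrylium ylide) | C=C(C)CC[C@@](O[Si](CC)(CC)CC)(C(C)C)c1[o+]cccc1[O-] | intermediate
14 | 5-methyl-2-(propan-2-yl)-2-(triethylsilyloxy)-11-oxatricyclo[5.3.1.0^1,5]undec-8-en-10-one; daucane numbering: 5α,9α oxygen bridge, 1β-methyl, 4β-silyloxy, 6-oxo, 7-ene | O=C2C=C[C@@H]4C[C@@]3(C)CC[C@@](O[Si](CC)(CC)CC)(C(C)C)[C@]23O4 | intermediate
15 | 5α,9α-epoxy-4β-(triethylsilyloxy)-8βH-daucan-6-one (8α-methyl, 1β-methyl) | O=C2C[C@@H](C)[C@@H]4C[C@@]3(C)CC[C@@](O[Si](CC)(CC)CC)(C(C)C)[C@]23O4 | intermediate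
16 | 9α-hydroxy-4β-(triethylsilyloxy)-5αH,8βH-daucan-6-one (trans-fused, 1β-methyl) | O=C2C[C@@H](C)[C@@H](O)C[C@@]3(C)CC[C@@](O[Si](CC)(CC)CC)(C(C)C)[C@H]23 | intermediate
17 | 4β-(triethylsilyloxy)-6,9α-bis(trimethylsilyloxy)-5αH,8βH-dauc-6-ene | C[Si](C)(C)OC2=C[C@@H](C)[C@@H](O[Si](C)(C)C)C[C@@]3(C)CC[C@@](O[Si](CC)(CC)CC)(C(C)C)[C@H]23 | intermediate
18 | 4β-(triethylsilyloxy)-9α-(trimethylsilyloxy)-5αH-dauc-7-en-6-one | O=C2C=C(C)[C@@H](O[Si](C)(C)C)C[C@@]3(C)CC[C@@](O[Si](CC)(CC)CC)(C(C)C)[C@H]23 | intermediate
19 | 4β,9α-dihydroxy-5αH-dauc-7-en-6-one | O=C2C=C(C)[C@@H](O)C[C@@]3(C)CC[C@@](O)(C(C)C)[C@H]23 | intermediate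
20 | 9β-(chloroacetoxy)-4β-hydroxy-5αH-dauc-7-en-6-one | O=C2C=C(C)[C@H](OC(=O)CCl)C[C@@]3(C)CC[C@@](O)(C(C)C)[C@H]23 | intermediate
21 | 9β-(chloroacetoxy)-5αH-dauc-7-ene-4β,6α-diol | O[C@H]2C=C(C)[C@H](OC(=O)CCl)C[C@@]3(C)CC[C@@](O)(C(C)C)[C@H]23 | intermediate
22 | 4-acetoxy-3-methoxybenzoic acid (O-acetylvanillic acid) | COc1cc(C(=O)O)ccc1OC(C)=O | starting material
23 | 4-acetoxy-3-methoxybenzoyl chloride | COc1cc(C(=O)Cl)ccc1OC(C)=O | intermediate
24 | 9β-(chloroacetoxy)-4β-hydroxy-5αH-dauc-7-en-6α-yl 4-acetoxy-3-methoxybenzoate | COc1cc(C(=O)O[C@H]2C=C(C)[C@H](OC(=O)CCl)C[C@@]3(C)CC[C@@](O)(C(C)C)[C@H]23)ccc1OC(C)=O | intermediate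
25 | (3R,3aS,4S,7R,8aR)-3,7-dihydroxy-6,8a-dimethyl-3-(propan-2-yl)-1,2,3,3a,4,7,8,8a-octahydroazulen-4-yl 4-hydroxy-3-methoxybenzoate (4β,9β-dihydroxy-5αH-dauc-7-en-6α-yl vanillate, CNP0189996.3) | COc1cc(C(=O)O[C@H]2C=C(C)[C@H](O)C[C@@]3(C)CC[C@@](O)(C(C)C)[C@H]23)ccc1O | target

Total step count: 18. Longest linear sequence: 18 steps (1 → 25); 4, 8 and 22 enter as purchased components.

Steps most likely to fail

Step 9. The alkene may add to the other face of the pyrylium if the isopropyl group rather than the ether oxygen takes the in-plane site (dipole repulsion between the ether and oxido oxygens works against the steric preference). That would invert C1, C5 and C9 relative to C4; ylide dimerisation is the lesser risk. The fallback replaces substrate control by catalyst control. It sets out from lactol 11, which is acylated with 4-(methylthio)benzoyl chloride (Et3N, DMAP, CH2Cl2) to give 6-[4-(methylthio)benzoyloxy]-2-[(3R)-2,6-dimethyl-3-(triethylsilyloxy)hept-6-en-3-yl]-2H-pyran-3(6H)-one F1. This ester is cyclised under the dual-catalysis conditions known for intramolecular oxidopyrylium [5+2] cycloadditions: a chiral primary aminothiourea such as 1-(trans-2-aminocyclohexyl)-3-[3,5-bis(trifluoromethyl)phenyl]thiourea (whichever enantiomer is matched to the required face), N,N'-bis[3,5-bis(trifluoromethyl)phenyl]thiourea and AcOH in toluene at 40 °C. The chiral aminopyrylium–benzoate ion pair then selects the face, and hydrolysis on work-up brings the material back to the route at 14.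

Step 11. External methanol may protonate the samarium enolate at C5 from the more open β face instead of the proton arriving on the α face from the C9 oxygen, which would give the cis-fused ketone. The fallback puts C5 under thermodynamic instead of kinetic control in a separate operation. It sets out from 15: the reduction is run as before and the crude ketone, containing the C5 epimer 9α-hydroxy-4β-(triethylsilyloxy)-5βH,8βH-daucan-6-one F2, is equilibrated through the C5 enolate with a mild base (DBU, toluene, rt). The base is kept mild because the C4 silyloxy group is β to that enolate. The trans-fused ketone, in which C6 lies beside the smaller substituent of each flanking quaternary carbon (CH3 on C1, O on C4), should predominate, and the material comes back at 16.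

Step 15. Displacement at C9 must come from the β face, past the C1 methyl in a 1,3-relation, so elimination of the oxyphosphonium salt to a dienone, or no reaction, may take over. The fallback inverts C9 by oxidation and reduction. It sets out from 19: MnO2 (CH2Cl2, rt) oxidises the allylic C9 alcohol to 4β-hydroxy-5αH-dauc-7-ene-6,9-dione F3. NaBH4 with CeCl3·7H2O in MeOH at −78 °C should then reduce the less hindered C9 carbonyl (C6 is shielded by C5 and its two quaternary neighbours) from the α face, anti to the C1 methyl, to give 4β,9β-dihydroxy-5αH-dauc-7-en-6-one F4. Chloroacetic anhydride and pyridine (CH2Cl2, 0 °C) acylate its secondary hydroxyl, and the route is rejoined at 20.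

Further compounds
F1 | step 9 | 6-[4-(methylthio)benzoyloxy]-2-[(3R)-2,6-dimethyl-3-(triethylsilyloxy)hept-6-en-3-yl]-2H-pyran-3(6H)-one | C=C(C)CC[C@@](O[Si](CC)(CC)CC)(C(C)C)C1OC(OC(=O)c2ccc(SC)cc2)C=CC1=O
F2 | step 11 | 9α-hydroxy-4β-(triethylsilyloxy)-5βH,8βH-daucan-6-one (C5 epimer of 16) | O=C2C[C@@H](C)[C@@H](O)C[C@@]3(C)CC[C@@](O[Si](CC)(CC)CC)(C(C)C)[C@@H]23
F3 | step 15 | 4β-hydroxy-5αH-dauc-7-ene-6,9-dione | O=C2C=C(C)C(=O)C[C@@]3(C)CC[C@@](O)(C(C)C)[C@H]23
F4 | step 15 | 4β,9β-dihydroxy-5αH-dauc-7-en-6-one | O=C2C=C(C)[C@H](O)C[C@@]3(C)CC[C@@](O)(C(C)C)[C@H]23
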